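A leftover opens the reading. Friday's flask was charged with 0.500 G per E, less G than E, and its D flattens near 12.4% of the E charged from about 40.0 min. So G reads as the limiting reagent and E as the leftover.

| flask | E | G | temperature | remark | time |
|---|---|---|---|---|---|
| Sunday's | 0.070 M | 0.055 M | −25 °C | run made earlier |  |
| Friday's | 0.11 M | 0.055 M | 0 °C | run made earlier |  |
| Wednesday's | 0.050 M | 0.028 M | −25 °C | run made earlier |  |
| south-west | 0.050 M | 0.0550 M | 0 °C |  | 2.5 h |
| north-east | 0.050 M | 0.0550 M | 20 °C |  | 2.5 h |
| north-west | 0.050 M | 0.0550 M | −20 °C |  | 2.5 h |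

Sunday's run (percent of the E charged)

| time / h | D / % |
|---|---|
| 0.500 | 0.4 |
| 1.33 | 3.2 |
| 2.50 | 6.9 |
| 3.00 | 8.5 |
| 5.00 | 12.1 |

Friday's run (percent of the E charged)

| time / min | D / % |
|---|---|
| 20.0 | 8.8 |
| 40.0 | 11.4 |
| 50.0 | 10.9 |
| 80.0 | 12.4 |
| 90.0 | 12.0 |

Wednesday's run (percent of the E charged)

| time / h | D / % |
|---|---|
| 0.500 | 0 |
| 1.33 | 0.5 |
| 2.50 | 2.7 |
| 3.00 | 3.5 |
| 5.00 | 5.8 |

(standard deviation of a reading: 0.3 percentage points)

- the numbers in the tables scatter by 0.3 percentage points (one standard deviation)

* the flask with the highest amount of D, in percent of the E charged ("all alike" if they lie within 1.5 percentage points) (south-west / north-east / north-west / all alike)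
* final D, as a percentage of the E charged, in south-west
* final D, as a percentage of the E charged, in north-east
* final D, as a percentage of the E charged, in north-west

Sunday's D starts with a lag, at 0.4% after 0.500 h, so D comes through an intermediate, but Friday's flat stretch gives a usable time. The steps pair two species, and Friday's flask has the G charge and the temperature of south-west, so I stretch Friday's time by the ratio of the E charges, which gives 1.47 h for south-west at 0 °C. This stopping time, the time by which G ceases to feed D at a given temperature and charge, is shorter than the 2.5 h allowed. So my reckoning has south-west finished at the asked time, with north-east at 20 °C finished too. But north-west at −20 °C stands close to Sunday's −25 °C, whose D still climbs from 8.5% to 12.1%, so it should still be running. The stopping time gives no height for D.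

The forecast says all alike, with south-west at 40% (range 35% to 45%), north-east at 41% (36% to 46%) and north-west at 14% (10% to 19%), on the ground that “complete consumption gives D” of about 41%.

The flasks give 33.3% in south-west, 36.7% in north-east and 14.6% in north-west, so north-east leads, and south-west lies 6.7 percentage points below the forecast.

    E + G → L (k = 0.00180 L mol⁻¹ s⁻¹, Ea = 62.0 kJ mol⁻¹)
    G + L → D (k = 0.00289 L mol⁻¹ s⁻¹, Ea = 60.0 kJ mol⁻¹)
    G + D → J (k = 0.00126 L mol⁻¹ s⁻¹, Ea = 42.0 kJ mol⁻¹)
    2 E → Z (k = 1.54 × 10⁻⁴ L mol⁻¹ s⁻¹, Ea = 62.0 kJ mol⁻¹)
    (constants at −20 °C)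

South-west, with its stopping time of 1.47 h, holds 4.85% of its G at 1.25 h and 0.398% at 2.50 h; by then the half-life of E through the step with G is 56 h against a run of 2.5 h, and D still reads 33.4% at 25.0 h. A further flask, south-west with 0.020 M of E and its G, temperature and time held, has a reckoned stopping time of 3.67 h, longer than its 2.5 h, and it ends with 20% of its G unused and D at 46.9%.

(The readings were generated by integration with made-up constants, and the scatter is random.)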